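## Structural features

- The target is a flavanone: benzene ring A is fused to dihydropyranone ring C (a chroman-4-one), C2 carries a 2,4,6-trihydroxyphenyl ring B, and C6 carries a ten-carbon lavandulyl chain through a CH2 group.
- There are two stereocentres, C2 (S) and the branching carbon of the side chain (S by the CIP rules, with the spatial arrangement of (R)-lavandulol). Ring A and five bonds separate them, so neither can control the other and each must be introduced on its own.
- The side chain is a β-branched, non-allylic primary alkyl group, so it cannot be put on a phenol by the C-alkylation used for prenyl groups. Its 1,1-disubstituted and trisubstituted alkenes cyclise onto O5 or O7 under acid.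
- C2 is a benzylic ether carbon flanked by the two ortho hydroxyls of ring B. Once these are free, the C2–O1 bond can open, either by ring-B-assisted ionisation or by retro-oxa-Michael reaction through the C3 enolate, and the C2 configuration is then lost.
- The real difficulties are the placement of the chain at C6 and not C8, the attachment of the chain without touching its stereocentre, and the setting and keeping of C2 next to a doubly ortho-substituted aryl group.
- The key step uses the fact that C6 lies between O5 and O7 and para to C8a, the carbon that bears O1. Before ring C exists, ring A is therefore a 4-alkyl-3,5-dioxygenated phenyl ether whose two ortho carbons are equivalent; whichever one attacks the acyl carbon becomes C4a, and the chain ends at C6.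

## Logic of the disconnections

**25 ⇒ 24 ⇒ 23 (O–acyl and O–Si bonds).** The five phenols are masked in two sets. Ring B carries acetates, which keep it electron-poor, and they are cleaved last because free ring-B hydroxyls are what make C2 labile. Ring A carries silyl ethers, which keep it electron-rich. The forward steps must therefore be a buffered fluoride cleavage and a neutral transesterification.

**23 ⇒ 20 (C4–C4a bond, ring C).** Cutting the aryl ketone bond opens ring C and leaves an acyclic acid whose only ring-forming site is one of two equivalent ortho carbons. The regiochemical problem disappears and C2 becomes an ordinary ether stereocentre. The forward step needs a strongly electrophilic acyl carbon in a medium free of protic acid, and a ring B that does not support a benzylic cation.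

**20 ⇒ 18 ⇒ 17 ⇒ 8 + 16 (oxidation level, O–Si, then the benzylic C–O bond).** The acid is taken back to a primary alcohol and its silyl ether, so that the ether bond can be cut without a β-carbonyl group that would invite elimination. Cutting the benzylic C–O bond divides the molecule into two halves of similar size and puts the C2 problem on a carbinol. The forward step must be a clean SN2 inversion at a benzylic carbon with two ortho substituents, so 16 must be (R) and ring B must be acceptor-substituted.

**8 ⇒ 7 ⇒ 3 + 6 (C–O through C–B, then the aryl–CH2 bond).** The phenol oxygen is traced to a boronate and the side chain to a primary alkylzinc. A cross-coupling is used because the chain is not allylic, and because bond formation at CH2 leaves the stereocentre one carbon away untouched. The forward coupling must proceed at a bromide flanked by two silyloxy groups and must leave the boronate alone, which a base-free Negishi coupling does.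

**3 ⇒ 2 ⇒ 1 and 6 ⇒ 5 ⇒ 4.** The boron is introduced by sterically governed C–H borylation of 2, in which the only unhindered C–H is para to bromine. The three ring-A oxygens are thus differentiated by symmetry and not by selective protection. The zinc reagent comes from the iodide of the chiral alcohol 4.

**16 ⇒ 15 ⇒ 12 ⇒ 10 ⇒ 9 (O–Si, C=C cleavage, then the carbinol C–C bond).** The monoprotected diol is traced to a homoallylic alcohol and this to aldehyde 10 by a catalytic enantioselective allylation, which sets the configuration that step 10 inverts. Every operation on this branch must avoid a free alkoxide next to the ortho acetates, so boron-bound, acidic or hindered-base conditions are chosen throughout.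

## Other disconnections considered

**Alternative 1:** The cut takes out C4 as a one-carbon unit and breaks C4a–C4, C4–C3 and O1–C2.
- Forward key step: 2-iodo-3,5-bis(methoxymethoxy)-4-[(S)-lavandulyl]phenol A2, carbon monoxide A3 and 2-ethynyl-1,3,5-tris(methoxymethoxy)benzene A4 combine under palladium catalysis to the flavone A1. An enantioselective 1,4-reduction of C2=C3 would then give the flavanone pentakis(methoxymethyl) ether A5, and acid would remove five acetals.
- In its favour: three bonds and ring C arise in one operation, which is better than the chosen plan in bond economy. No stereocentre exists during fragment assembly, so nothing can racemise early. The same ring-A symmetry is used, since iodination of either ortho position of the para-phenol is equivalent; on this point the two plans are equal. The step count would be equal or slightly lower.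
- Against it here: after the carbonylative coupling the phenol oxygen must add to the alkyne in the 6-endo sense, and the 5-exo mode competes. C2 then depends on an asymmetric conjugate reduction at a β-carbon bearing a twisted 2,6-disubstituted aryl group. Hydrogenation catalysts for chromones threaten the 1,1-disubstituted alkene and tend to reduce the ketone as well. Five acetals need acid, which the side-chain alkenes and a C2–O1 bond next to an electron-rich ring B tolerate least.
- Comparison: the chosen plan forms fewer bonds in its key step, but takes C2 from a carbinol of known configuration by a stereospecific displacement and ends under neutral conditions. It is weaker in convergence and stronger in stereochemical and end-game safety.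

**Alternative 2:** The cut breaks C8–C8a and C4a–C5, so ring A is built last.
- Forward key step: 1-methoxy-2-[(S)-lavandulyl]-1,3-bis(trimethylsilyloxy)buta-1,3-diene A7 adds to (2S)-5-bromo-2-(2,4,6-triacetoxyphenyl)-2,3-dihydro-4H-pyran-4-one A8. The adduct aromatises by loss of the bromide and the methoxy group and gives A6, which is identical with 24.
- In its favour: the position of the side chain is fixed by the polarity of the diene, which is equal to the chosen plan in certainty, by polarity instead of symmetry. Ring A arrives with O5 and O7 free, so the end-game is one step instead of two, which is better. C2 would come from a catalytic hetero-Diels–Alder reaction of 10 with a 1-alkoxy-3-silyloxybutadiene, which avoids any displacement at a hindered benzylic carbon; this is also better.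
- Against it here: the dienophile is a vinylogous ester and a reluctant 2π partner even with the α-bromine. The diene is fully substituted at its ketene acetal end and branched at C2, so heat or a Lewis acid would be needed. A 2-aryl-dihydropyranone can then epimerise by retro-oxa-Michael opening. The aromatisation releases a strong acid next to two alkenes. The diene requires C-alkylation of an acetoacetic ester with the sluggish iodide 5.
- Comparison: step economy is about equal. The chosen plan rests on one cationic ring closure of a well-known type, while this one needs a demanding cycloaddition and two eliminations in one pot.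

**Alternative 3:** The cut breaks C3–C4 and O1–C2.
- Forward key step: 2-hydroxy-4,6-bis(tert-butyldimethylsilyloxy)-5-[(S)-lavandulyl]benzaldehyde A10 and trimethyl orthoformate A11 give, under acid, a 4-methoxy ortho-quinone methide as its oxocarbenium ion. This adds 2-ethenylbenzene-1,3,5-triyl triacetate A12 in an inverse-demand [4+2] reaction to the 2,4-cis 4-methoxyflavan A9. Two further steps, ether hydrolysis and oxidation at C4, would lead to 23.
- In its favour: both partners are short, A10 by ortho-formylation of 8 and A12 by methylenation of 10, which is better than the chosen plan in fragment preparation. No hindered SN2 step is needed. The ring-A symmetry is used equally, since either ortho position of 8 can be formylated.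
- Against it here: the cycloaddition fixes only the relation of C2 to C4. Nothing in the substrates controls the absolute configuration, so an external chiral acid would have to, and the C4 stereocentre is then destroyed. The alkene A12 is twisted and deactivated by three acetoxy groups, while this cycloaddition wants an electron-rich alkene; the groups that later protect C2 work against the key step. The acid needed for the oxocarbenium ion meets the side-chain alkenes.
- Comparison: step count is about equal. The chosen plan is clearly stronger on absolute configuration and weaker on convergence.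

Key step: step 13

## Remarks on the chemistry (assumptions)

- In the names below, "(S)-lavandulyl" means the (2S)-5-methyl-2-(prop-1-en-2-yl)hex-4-en-1-yl group. It has the spatial arrangement of (R)-lavandulol; the descriptor changes from R to S only because CH2–aryl ranks below isopropenyl while CH2–O, CH2–I and CH2–Zn rank above it. No structure needed a change of constitution or configuration.
- Design points tightened around acid 20:
  - The para oxygen of ring A is placed by C–H borylation and not by selective protection.
  - The primary hydroxyl carries a triethylsilyl group, which is orthogonal to the aryl silyl ethers and the acetates.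
  - The carbinol flanked by two ortho acetoxy groups is made and handled only under boron-bound, acidic or hindered-base conditions, because an alkoxide there would take up an acetyl group.
- 2-Bromobenzene-1,3-diol, (R)-lavandulol and 2,4,6-trihydroxybenzaldehyde are taken as commercial.
- The sense of induction in step 7 is assumed by analogy with simple aryl aldehydes.

## Route

Step 1
Reactants: 1 2-bromobenzene-1,3-diol
Product: 2 2-bromo-1,3-bis(tert-butyldimethylsilyloxy)benzene
Conditions: TBSCl (2.4 equiv), imidazole (5 equiv), DMF, 0 °C → rt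
Reagents that add atoms: tert-butyldimethylsilyl chloride, CC(C)(C)[Si](C)(C)Cl
Why: Standard silylation of phenols with a silyl chloride and imidazole; both hydroxyls are equivalent, and the silyl ethers are the donor groups that ring A needs in step 13.

Step 2
Reactants: 2 2-bromo-1,3-bis(tert-butyldimethylsilyloxy)benzene
Product: 3 2-[4-bromo-3,5-bis(tert-butyldimethylsilyloxy)phenyl]-4,4,5,5-tetramethyl-1,3,2-dioxaborolane
Conditions: B2pin2 (1.0 equiv), [Ir(OMe)(cod)]2 (1.5 mol%), 4,4′-di-tert-butyl-2,2′-bipyridine (3 mol%), THF, 80 °C
Reagents that add atoms: bis(pinacolato)diboron, CC1(C)OB(OC1(C)C)B1OC(C)(C)C(C)(C)O1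
Why: Iridium-catalysed aromatic C–H borylation is governed by steric access; C5 is the only C–H without an ortho substituent, so boron enters para to bromine and the future phenol oxygen is placed by the mirror symmetry of 2. Aryl bromides and silyl ethers are tolerated.

Step 3
Reactants: 4 (R)-lavandulol, (2R)-5-methyl-2-(prop-1-en-2-yl)hex-4-en-1-ol
Product: 5 (R)-lavandulyl iodide, (5R)-6-iodo-2-methyl-5-(prop-1-en-2-yl)hex-2-ene
Conditions: PPh3, I2, imidazole, CH2Cl2, 0 °C → rt, dark
Reagents that add atoms: iodine, II
Why: Appel-type iodination of a primary alcohol by SN2 at CH2; the neighbouring stereocentre is not a reaction centre, and the buffered medium should not isomerise the alkenes.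

Step 4
Reactants: 5 (R)-lavandulyl iodide; 3 2-[4-bromo-3,5-bis(tert-butyldimethylsilyloxy)phenyl]-4,4,5,5-tetramethyl-1,3,2-dioxaborolane
Product: 7 2-{3,5-bis(tert-butyldimethylsilyloxy)-4-[(S)-lavandulyl]phenyl}-4,4,5,5-tetramethyl-1,3,2-dioxaborolane, via alkylzinc iodide 6 (not isolated)
Conditions: 5, Zn dust (activated), LiCl, THF, 40 °C; then 3, Pd(OAc)2 (3 mol%), SPhos (6 mol%), THF, 50 °C
Reagents that add atoms: none
Why: Negishi coupling of a primary alkylzinc halide with an aryl bromide; zinc insertion and transmetalation occur at CH2 and leave the β-stereocentre alone, and without base the pinacol boronate is a spectator. The dialkylbiarylphosphine is chosen for oxidative addition at a bromide with two ortho substituents and for reductive elimination ahead of β-hydride loss.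

Step 5
Reactants: 7 2-{3,5-bis(tert-butyldimethylsilyloxy)-4-[(S)-lavandulyl]phenyl}-4,4,5,5-tetramethyl-1,3,2-dioxaborolane
Product: 8 3,5-bis(tert-butyldimethylsilyloxy)-4-[(S)-lavandulyl]phenol
Conditions: NaBO3·4H2O (3 equiv), THF–H2O (1:1), 0 °C → rt
Reagents that add atoms: sodium perborate, [Na+].[Na+].O[B-]1(O)OO[B-](O)(O)OO1
Why: Oxidation of an arylboronic ester to the phenol by perborate (aryl shift from boron to oxygen, then hydrolysis), the mild form of the hydroboration work-up, which leaves isolated alkenes and hindered aryl silyl ethers alone.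

Step 6
Reactants: 9 2,4,6-trihydroxybenzaldehyde
Product: 10 2-formylbenzene-1,3,5-triyl triacetate
Conditions: Ac2O (3.6 equiv), pyridine, DMAP (2 mol%), CH2Cl2, 0 °C
Reagents that add atoms: acetic anhydride, CC(=O)OC(C)=O
Why: Acetylation of the three phenols; the acetates make ring B acceptor-substituted, which step 10 needs for a clean SN2 course and step 13 needs against C2–O1 ionisation, and they can be removed by neutral transesterification.

Step 7
Reactants: 10 2-formylbenzene-1,3,5-triyl triacetate
Product: 12 (1R)-1-(2,4,6-triacetoxyphenyl)but-3-en-1-ol, via pinacol borate ester 11 (not isolated)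
Conditions: allylB(pin) (1.3 equiv), (R)-TRIP phosphoric acid (5 mol%), toluene, −30 °C; pH 7 buffer
Reagents that add atoms: allylboronic acid pinacol ester, C=CCB1OC(C)(C)C(C)(C)O1
Why: Chiral phosphoric acid-catalysed allylboration of an aromatic aldehyde through a closed six-membered transition state; the (R)-acid is expected, by analogy with simple aryl aldehydes, to give the (R)-alcohol (to be confirmed on 12, otherwise the enantiomeric acid is used). The oxygen stays bound to boron until the neutral work-up, so no free alkoxide sits next to the ortho acetates.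

Step 8
Reactants: 12 (1R)-1-(2,4,6-triacetoxyphenyl)but-3-en-1-ol
Product: 15 (1R)-1-(2,4,6-triacetoxyphenyl)propane-1,3-diol, via secondary ozonide 13 (not isolated), via β-hydroxy aldehyde 14 (not isolated)
Conditions: O3, CH2Cl2, −78 °C; PPh3, −78 → 0 °C; NaBH(OAc)3, AcOH, 0 °C → rt
Reagents that add atoms: ozone, [O-][O+]=O
Why: Ozonolysis of the only alkene (the triacetoxyarene is deactivated), reduction of the ozonide by the phosphine and of the aldehyde by NaBH(OAc)3, which spares aryl acetates and keeps the medium acidic. The stereocentre is not involved.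

Step 9
Reactants: 15 (1R)-1-(2,4,6-triacetoxyphenyl)propane-1,3-diol
Product: 16 (1R)-1-(2,4,6-triacetoxyphenyl)-3-(triethylsilyloxy)propan-1-ol
Conditions: TESOTf (1.0 equiv), 2,6-lutidine, CH2Cl2, −78 °C
Reagents that add atoms: triethylsilyl trifluoromethanesulfonate, CC[Si](CC)(CC)OS(=O)(=O)C(F)(F)F
Why: The primary hydroxyl is silylated in preference to the secondary benzylic one, which is flanked by two ortho substituents; the hindered, non-nucleophilic base at low temperature should not promote acetyl migration. The triethylsilyl ether can later be removed without loss of the aryl silyl ethers.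

Step 10
Reactants: 16 (1R)-1-(2,4,6-triacetoxyphenyl)-3-(triethylsilyloxy)propan-1-ol; 8 3,5-bis(tert-butyldimethylsilyloxy)-4-[(S)-lavandulyl]phenol
Product: 17 2-[(1S)-1-{3,5-bis(tert-butyldimethylsilyloxy)-4-[(S)-lavandulyl]phenoxy}-3-(triethylsilyloxy)propyl]benzene-1,3,5-triyl triacetate
Conditions: PPh3 (1.5 equiv), DIAD (1.5 equiv), toluene, 0 °C → rt
Reagents that add atoms: none
Why: Mitsunobu etherification of a secondary benzylic alcohol with a phenol (pKa about 10); the phenoxide displaces the alkoxyphosphonium group with inversion, (R) to (S). The three acetoxy groups disfavour a benzylic cation, so the SN2 course should hold, as in known etherifications of 1-(2,6-disubstituted aryl)ethanols.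

Step 11
Reactants: 17 2-[(1S)-1-{3,5-bis(tert-butyldimethylsilyloxy)-4-[(S)-lavandulyl]phenoxy}-3-(triethylsilyloxy)propyl]benzene-1,3,5-triyl triacetate
Product: 18 2-[(1S)-1-{3,5-bis(tert-butyldimethylsilyloxy)-4-[(S)-lavandulyl]phenoxy}-3-hydroxypropyl]benzene-1,3,5-triyl triacetate
Conditions: AcOH–THF–H2O (3:1:1), rt
Reagents that add atoms: none
Why: Aqueous acetic acid cleaves a primary triethylsilyl ether far faster than aryl tert-butyldimethylsilyl ethers; the aryl acetates, the benzylic aryl ether and the alkenes are stable at this acidity.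

Step 12
Reactants: 18 2-[(1S)-1-{3,5-bis(tert-butyldimethylsilyloxy)-4-[(S)-lavandulyl]phenoxy}-3-hydroxypropyl]benzene-1,3,5-triyl triacetate
Product: 20 (3S)-3-{3,5-bis(tert-butyldimethylsilyloxy)-4-[(S)-lavandulyl]phenoxy}-3-(2,4,6-triacetoxyphenyl)propanoic acid, via β-aryloxy aldehyde 19 (not isolated)
Conditions: TEMPO (20 mol%), PhI(OAc)2 (2.5 equiv), MeCN–H2O (1:1), rt
Reagents that add atoms: water, O
Why: Oxoammonium-catalysed oxidation of a primary alcohol through the aldehyde hydrate to the acid; isolated alkenes, aryl ethers and esters are tolerated, and the slightly acidic medium disfavours β-elimination of the aryloxide from 19.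

Step 13
Reactants: 20 (3S)-3-{3,5-bis(tert-butyldimethylsilyloxy)-4-[(S)-lavandulyl]phenoxy}-3-(2,4,6-triacetoxyphenyl)propanoic acid
Product: 23 (2S)-5,7-bis(tert-butyldimethylsilyloxy)-6-[(S)-lavandulyl]-2-(2,4,6-triacetoxyphenyl)-2,3-dihydro-4H-chromen-4-one, via acid chloride 21 (not isolated), via acyl triflate 22 (not isolated)
Conditions: 1-chloro-N,N,2-trimethylprop-1-en-1-amine (1.2 equiv), CH2Cl2, 0 °C → rt; then 2,6-di-tert-butyl-4-methylpyridine (2.5 equiv), AgOTf (1.3 equiv), CH2Cl2, −78 → −30 °C
Reagents that add atoms: none
Why: The α-chloroenamine turns the acid into acid chloride 21 under neutral conditions, and AgOTf then precipitates AgCl and gives acyl triflate 22, in equilibrium with the acylium ion. An ortho carbon of ring A, activated by the ether oxygen and by the ortho and para silyloxy groups, attacks the acyl carbon and the hindered pyridine deprotonates the arenium ion; this is an intramolecular Friedel–Crafts acylation of the type long used to turn 3-aryloxypropanoic acids into chroman-4-ones, here with acyl triflate activation. Ring C closes in a 6-exo mode (the carbonyl oxygen stays outside the new ring) and only the C4–C4a bond is formed. No stereocentre is created; C2 comes from 20 unchanged, because C3 separates it from the acyl carbon and because ring B, with three acetoxy groups, does not support a benzylic cation, so the C2–O1 bond should not ionise at low temperature. Regioselectivity needs no control, since rotation about the aryl–oxygen bond interconverts the two ortho carbons and either closure leaves the side chain at C6. Chemoselectivity rests on the arene being far more nucleophilic than the two isolated alkenes, on the ortho positions of ring B being blocked and deactivated, and on the base removing TfOH before it can protonate the alkenes or cleave the silyl ethers.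

Step 14
Reactants: 23 (2S)-5,7-bis(tert-butyldimethylsilyloxy)-6-[(S)-lavandulyl]-2-(2,4,6-triacetoxyphenyl)-2,3-dihydro-4H-chromen-4-one
Product: 24 (2S)-5,7-dihydroxy-6-[(S)-lavandulyl]-2-(2,4,6-triacetoxyphenyl)-2,3-dihydro-4H-chromen-4-one
Conditions: HF·pyridine, pyridine, THF, 0 °C
Reagents that add atoms: none
Why: Fluoride cleaves the two aryl silyl ethers; excess pyridine buffers HF so that the alkenes are not protonated, and the aryl acetates stay on, so ring B is still deactivated and C2 is still protected against ionisation.

Step 15
Reactants: 24 (2S)-5,7-dihydroxy-6-[(S)-lavandulyl]-2-(2,4,6-triacetoxyphenyl)-2,3-dihydro-4H-chromen-4-one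
Product: 25 (2S)-5,7-dihydroxy-6-[(S)-lavandulyl]-2-(2,4,6-trihydroxyphenyl)-2,3-dihydro-4H-chromen-4-one
Conditions: NH4OAc (10 equiv), MeOH–H2O (4:1), rt
Reagents that add atoms: none
Why: Ammonium acetate catalyses transesterification of aryl acetates at about neutral pH; ring B is unveiled last because its free ortho and para hydroxyls are what make the C2–O1 bond labile. The neutral medium is meant to avoid chalcone formation and acid-induced cyclisation of the side chain.

## Compound list

1 | 2-bromobenzene-1,3-diol | Oc1cccc(O)c1Br | starting material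
2 | 2-bromo-1,3-bis(tert-butyldimethylsilyloxy)benzene | CC(C)(C)[Si](C)(C)Oc1cccc(O[Si](C)(C)C(C)(C)C)c1Br | intermediate
3 | 2-[4-bromo-3,5-bis(tert-butyldimethylsilyloxy)phenyl]-4,4,5,5-tetramethyl-1,3,2-dioxaborolane | CC(C)(C)[Si](C)(C)Oc1cc(B2OC(C)(C)C(C)(C)O2)cc(O[Si](C)(C)C(C)(C)C)c1Br | intermediate
4 | (R)-lavandulol, (2R)-5-methyl-2-(prop-1-en-2-yl)hex-4-en-1-ol | C=C(C)[C@@H](CC=C(C)C)CO | starting material
5 | (R)-lavandulyl iodide, (5R)-6-iodo-2-methyl-5-(prop-1-en-2-yl)hex-2-ene | C=C(C)[C@@H](CC=C(C)C)CI | intermediate
6 | [(2R)-5-methyl-2-(prop-1-en-2-yl)hex-4-en-1-yl]zinc iodide | C=C(C)[C@@H](CC=C(C)C)C[Zn]I | intermediate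
7 | 2-{3,5-bis(tert-butyldimethylsilyloxy)-4-[(2S)-5-methyl-2-(prop-1-en-2-yl)hex-4-en-1-yl]phenyl}-4,4,5,5-tetramethyl-1,3,2-dioxaborolane | C=C(C)[C@@H](CC=C(C)C)Cc1c(O[Si](C)(C)C(C)(C)C)cc(B2OC(C)(C)C(C)(C)O2)cc1O[Si](C)(C)C(C)(C)C | intermediate
8 | 3,5-bis(tert-butyldimethylsilyloxy)-4-[(2S)-5-methyl-2-(prop-1-en-2-yl)hex-4-en-1-yl]phenol | C=C(C)[C@@H](CC=C(C)C)Cc1c(O[Si](C)(C)C(C)(C)C)cc(O)cc1O[Si](C)(C)C(C)(C)C | intermediate
9 | 2,4,6-trihydroxybenzaldehyde | O=Cc1c(O)cc(O)cc1O | starting material
10 | 2-formylbenzene-1,3,5-triyl triacetate (2,4,6-triacetoxybenzaldehyde) | O=Cc1c(OC(C)=O)cc(OC(C)=O)cc1OC(C)=O | intermediate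
11 | 2-{[(1R)-1-(2,4,6-triacetoxyphenyl)but-3-en-1-yl]oxy}-4,4,5,5-tetramethyl-1,3,2-dioxaborolane | CC1(C)OB(O[C@H](CC=C)c2c(OC(C)=O)cc(OC(C)=O)cc2OC(C)=O)OC1(C)C | intermediate
12 | (1R)-1-(2,4,6-triacetoxyphenyl)but-3-en-1-ol | O[C@H](CC=C)c1c(OC(C)=O)cc(OC(C)=O)cc1OC(C)=O | intermediate
13 | (1R)-1-(2,4,6-triacetoxyphenyl)-2-(1,2,4-trioxolan-3-yl)ethan-1-ol (mixture at the ozonide carbon) | O[C@H](CC1OCOO1)c1c(OC(C)=O)cc(OC(C)=O)cc1OC(C)=O | intermediate
14 | (3R)-3-hydroxy-3-(2,4,6-triacetoxyphenyl)propanal | O[C@H](CC=O)c1c(OC(C)=O)cc(OC(C)=O)cc1OC(C)=O | intermediate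
15 | (1R)-1-(2,4,6-triacetoxyphenyl)propane-1,3-diol | O[C@H](CCO)c1c(OC(C)=O)cc(OC(C)=O)cc1OC(C)=O | intermediate
16 | (1R)-1-(2,4,6-triacetoxyphenyl)-3-(triethylsilyloxy)propan-1-ol | O[C@H](CCO[Si](CC)(CC)CC)c1c(OC(C)=O)cc(OC(C)=O)cc1OC(C)=O | intermediate
17 | 2-[(1S)-1-{3,5-bis(tert-butyldimethylsilyloxy)-4-[(S)-lavandulyl]phenoxy}-3-(triethylsilyloxy)propyl]benzene-1,3,5-triyl triacetate | C=C(C)[C@@H](CC=C(C)C)Cc1c(O[Si](C)(C)C(C)(C)C)cc(O[C@@H](CCO[Si](CC)(CC)CC)c2c(OC(C)=O)cc(OC(C)=O)cc2OC(C)=O)cc1O[Si](C)(C)C(C)(C)C | intermediate
18 | 2-[(1S)-1-{3,5-bis(tert-butyldimethylsilyloxy)-4-[(S)-lavandulyl]phenoxy}-3-hydroxypropyl]benzene-1,3,5-triyl triacetate | C=C(C)[C@@H](CC=C(C)C)Cc1c(O[Si](C)(C)C(C)(C)C)cc(O[C@@H](CCO)c2c(OC(C)=O)cc(OC(C)=O)cc2OC(C)=O)cc1O[Si](C)(C)C(C)(C)C | intermediate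
19 | (3S)-3-{3,5-bis(tert-butyldimethylsilyloxy)-4-[(S)-lavandulyl]phenoxy}-3-(2,4,6-triacetoxyphenyl)propanal | C=C(C)[C@@H](CC=C(C)C)Cc1c(O[Si](C)(C)C(C)(C)C)cc(O[C@@H](CC=O)c2c(OC(C)=O)cc(OC(C)=O)cc2OC(C)=O)cc1O[Si](C)(C)C(C)(C)C | intermediate
20 | (3S)-3-{3,5-bis(tert-butyldimethylsilyloxy)-4-[(S)-lavandulyl]phenoxy}-3-(2,4,6-triacetoxyphenyl)propanoic acid | C=C(C)[C@@H](CC=C(C)C)Cc1c(O[Si](C)(C)C(C)(C)C)cc(O[C@@H](CC(=O)O)c2c(OC(C)=O)cc(OC(C)=O)cc2OC(C)=O)cc1O[Si](C)(C)C(C)(C)C | intermediate
21 | (3S)-3-{3,5-bis(tert-butyldimethylsilyloxy)-4-[(S)-lavandulyl]phenoxy}-3-(2,4,6-triacetoxyphenyl)propanoyl chloride | C=C(C)[C@@H](CC=C(C)C)Cc1c(O[Si](C)(C)C(C)(C)C)cc(O[C@@H](CC(=O)Cl)c2c(OC(C)=O)cc(OC(C)=O)cc2OC(C)=O)cc1O[Si](C)(C)C(C)(C)C | intermediate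
22 | (3S)-3-{3,5-bis(tert-butyldimethylsilyloxy)-4-[(S)-lavandulyl]phenoxy}-3-(2,4,6-triacetoxyphenyl)propanoyl trifluoromethanesulfonate | C=C(C)[C@@H](CC=C(C)C)Cc1c(O[Si](C)(C)C(C)(C)C)cc(O[C@@H](CC(=O)OS(=O)(=O)C(F)(F)F)c2c(OC(C)=O)cc(OC(C)=O)cc2OC(C)=O)cc1O[Si](C)(C)C(C)(C)C | intermediate
23 | (2S)-5,7-bis(tert-butyldimethylsilyloxy)-6-[(2S)-5-methyl-2-(prop-1-en-2-yl)hex-4-en-1-yl]-2-(2,4,6-triacetoxyphenyl)-2,3-dihydro-4H-chromen-4-one | C=C(C)[C@@H](CC=C(C)C)Cc1c(O[Si](C)(C)C(C)(C)C)cc2c(c1O[Si](C)(C)C(C)(C)C)C(=O)C[C@@H](c1c(OC(C)=O)cc(OC(C)=O)cc1OC(C)=O)O2 | intermediate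
24 | (2S)-5,7-dihydroxy-6-[(2S)-5-methyl-2-(prop-1-en-2-yl)hex-4-en-1-yl]-2-(2,4,6-triacetoxyphenyl)-2,3-dihydro-4H-chromen-4-one | C=C(C)[C@@H](CC=C(C)C)Cc1c(O)cc2c(c1O)C(=O)C[C@@H](c1c(OC(C)=O)cc(OC(C)=O)cc1OC(C)=O)O2 | intermediate
25 | (2S)-5,7-dihydroxy-6-[(2S)-5-methyl-2-(prop-1-en-2-yl)hex-4-en-1-yl]-2-(2,4,6-trihydroxyphenyl)-2,3-dihydro-4H-chromen-4-one | C=C(C)[C@@H](CC=C(C)C)Cc1c(O)cc2c(c1O)C(=O)C[C@@H](c1c(O)cc(O)cc1O)O2 | target

## Step count and least certain steps

Total: 15 steps. Longest linear sequence: 10 steps (1 → 2 → 3 → 7 → 8 → 17 → 18 → 20 → 23 → 24 → 25, steps 1, 2, 4, 5 and 10–15; the branch from 9 through steps 6–15 is equally long).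

**Step 13 (key step).** The most likely failure is heterolysis of the benzylic C2–O1 bond under the Lewis-acidic conditions, with loss of the C2 configuration or fragmentation. A second risk is a closure slowed by crowding at the ortho carbon, which would let the acyl triflate eliminate the aryloxide by way of the ketene. Both arise because a very electrophilic acyl carbon sits β to an aryl ether.
The fallback sets out from 20 and returns at 23, and replaces electrophilic acylation by organometallic acylation of the same carbon. N-Iodosuccinimide (MeCN, −20 °C) iodinates one of the two equivalent ortho positions of ring A to give (3S)-3-{3,5-bis(tert-butyldimethylsilyloxy)-2-iodo-4-[(S)-lavandulyl]phenoxy}-3-(2,4,6-triacetoxyphenyl)propanoic acid F1. EtSH and EDC·HCl convert it into S-ethyl (3S)-3-{3,5-bis(tert-butyldimethylsilyloxy)-2-iodo-4-[(S)-lavandulyl]phenoxy}-3-(2,4,6-triacetoxyphenyl)propanethioate F2. Zinc insertion (Zn, LiCl, THF) gives the arylzinc iodide of this thioester F3, which is not isolated and closes ring C on the thioester under PdCl2(PPh3)2 catalysis, a Fukuyama coupling run intramolecularly, to give 23. No acylium ion or Lewis acid is involved, and aryl acetates, silyl ethers and alkenes are inert to organozinc reagents.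

**Step 10.** The most likely failure is a slow bimolecular displacement at the benzylic carbon between two ortho acetoxy groups. Elimination, transfer of an acetyl group to the carbinol oxygen, or participation of an ortho acetoxy carbonyl (erosion of the inversion) could then compete.
The fallback sets out from 3 and 16 and returns at 17, and changes the order of fragment union. Perborate oxidation of 3 gives 4-bromo-3,5-bis(tert-butyldimethylsilyloxy)phenol F4, a smaller and somewhat more acidic nucleophile that should raise the rate of substitution relative to the side reactions. Mitsunobu reaction of F4 with 16 gives 2-[(1S)-1-{4-bromo-3,5-bis(tert-butyldimethylsilyloxy)phenoxy}-3-(triethylsilyloxy)propyl]benzene-1,3,5-triyl triacetate F5. Negishi coupling of F5 with 6 (Pd(OAc)2, SPhos) then installs the side chain and gives 17; alkylzinc halides do not attack acetates or silyl ethers.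

**Step 7.** The most likely failure is insufficient facial selectivity, because the formyl group of a 2,6-disubstituted aldehyde is shielded on both sides and the catalyst pocket may not fit. Acetyl transfer to the new oxygen is a lesser risk.
The fallback sets out from 16 of insufficient enantiomeric purity (reached by steps 7–9, if necessary without the catalyst) and returns at 16, and sets the stereocentre by reduction instead of addition. Dess–Martin periodinane oxidises 16 to 1-(2,4,6-triacetoxyphenyl)-3-(triethylsilyloxy)propan-1-one F6. A CBS reduction ((S)-2-methyl-oxazaborolidine, catecholborane, toluene, −40 °C) should then give (R)-16 if the aryl group acts as the larger substituent; otherwise the enantiomeric catalyst is used. The conditions are non-basic throughout.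

**Step 4.** The most likely failure is slow oxidative addition and reductive elimination at the bromide between two silyloxy groups, so that β-hydride elimination of the alkylpalladium species and protodehalogenation take over.
The fallback sets out from 3 and 5 and returns at 7, and reverses the polarity of the coupling. Zinc dust with catalytic CoBr2 in MeCN converts 3 into [2,6-bis(tert-butyldimethylsilyloxy)-4-(4,4,5,5-tetramethyl-1,3,2-dioxaborolan-2-yl)phenyl]zinc bromide F7. This arylzinc is coupled with the primary iodide 5 under Ni(acac)2 and 4-fluorostyrene in THF–NMP at −15 °C. The hindered partner is then the nucleophile and the unhindered primary iodide the electrophile.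

**Step 15.** The most likely failure is erosion of the C2 configuration once the ring-B hydroxyls are free, by phenoxide-assisted opening of the C2–O1 bond or retro-oxa-Michael opening to the chalcone in a buffer that allows some phenoxide. Incomplete cleavage of the two hindered ortho acetates is a second risk.
The fallback sets out from 24 and returns at 25 without a new compound. Chemical transesterification is replaced by enzymatic alcoholysis with immobilised Candida antarctica lipase B and n-butanol in tert-butyl methyl ether at 30 °C. This medium is non-aqueous and non-basic, so phenoxides are not formed and the acyl groups are transferred through the acyl-enzyme.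

## Further compounds

F1 | step 13 | (3S)-3-{3,5-bis(tert-butyldimethylsilyloxy)-2-iodo-4-[(S)-lavandulyl]phenoxy}-3-(2,4,6-triacetoxyphenyl)propanoic acid | C=C(C)[C@@H](CC=C(C)C)Cc1c(O[Si](C)(C)C(C)(C)C)cc(O[C@@H](CC(=O)O)c2c(OC(C)=O)cc(OC(C)=O)cc2OC(C)=O)c(I)c1O[Si](C)(C)C(C)(C)C
F2 | step 13 | S-ethyl (3S)-3-{3,5-bis(tert-butyldimethylsilyloxy)-2-iodo-4-[(S)-lavandulyl]phenoxy}-3-(2,4,6-triacetoxyphenyl)propanethioate | C=C(C)[C@@H](CC=C(C)C)Cc1c(O[Si](C)(C)C(C)(C)C)cc(O[C@@H](CC(=O)SCC)c2c(OC(C)=O)cc(OC(C)=O)cc2OC(C)=O)c(I)c1O[Si](C)(C)C(C)(C)C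
F3 | step 13 | arylzinc iodide of F2 (zinc in place of iodine) | C=C(C)[C@@H](CC=C(C)C)Cc1c(O[Si](C)(C)C(C)(C)C)cc(O[C@@H](CC(=O)SCC)c2c(OC(C)=O)cc(OC(C)=O)cc2OC(C)=O)c([Zn]I)c1O[Si](C)(C)C(C)(C)C
F4 | step 10 | 4-bromo-3,5-bis(tert-butyldimethylsilyloxy)phenol | CC(C)(C)[Si](C)(C)Oc1cc(O)cc(O[Si](C)(C)C(C)(C)C)c1Br
F5 | step 10 | 2-[(1S)-1-{4-bromo-3,5-bis(tert-butyldimethylsilyloxy)phenoxy}-3-(triethylsilyloxy)propyl]benzene-1,3,5-triyl triacetate | CC(C)(C)[Si](C)(C)Oc1cc(O[C@@H](CCO[Si](CC)(CC)CC)c2c(OC(C)=O)cc(OC(C)=O)cc2OC(C)=O)cc(O[Si](C)(C)C(C)(C)C)c1Br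
F6 | step 7 | 1-(2,4,6-triacetoxyphenyl)-3-(triethylsilyloxy)propan-1-one | O=C(CCO[Si](CC)(CC)CC)c1c(OC(C)=O)cc(OC(C)=O)cc1OC(C)=O
F7 | step 4 | [2,6-bis(tert-butyldimethylsilyloxy)-4-(4,4,5,5-tetramethyl-1,3,2-dioxaborolan-2-yl)phenyl]zinc bromide | CC(C)(C)[Si](C)(C)Oc1cc(B2OC(C)(C)C(C)(C)O2)cc(O[Si](C)(C)C(C)(C)C)c1[Zn]Br
F0 | step 15 | none | none
A1 | alternative 1 | 5,7-bis(methoxymethoxy)-6-[(S)-lavandulyl]-2-[2,4,6-tris(methoxymethoxy)phenyl]-4H-chromen-4-one | C=C(C)[C@@H](CC=C(C)C)Cc1c(OCOC)cc2oc(-c3c(OCOC)cc(OCOC)cc3OCOC)cc(=O)c2c1OCOC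
A2 | alternative 1 | 2-iodo-3,5-bis(methoxymethoxy)-4-[(S)-lavandulyl]phenol | C=C(C)[C@@H](CC=C(C)C)Cc1c(OCOC)cc(O)c(I)c1OCOC
A3 | alternative 1 | carbon monoxide | [C-]#[O+]
A4 | alternative 1 | 2-ethynyl-1,3,5-tris(methoxymethoxy)benzene | C#Cc1c(OCOC)cc(OCOC)cc1OCOC
A5 | alternative 1 | (2S)-5,7-bis(methoxymethoxy)-6-[(S)-lavandulyl]-2-[2,4,6-tris(methoxymethoxy)phenyl]-2,3-dihydro-4H-chromen-4-one | C=C(C)[C@@H](CC=C(C)C)Cc1c(OCOC)cc2c(c1OCOC)C(=O)C[C@@H](c1c(OCOC)cc(OCOC)cc1OCOC)O2
A6 | alternative 2 | (2S)-5,7-dihydroxy-6-[(S)-lavandulyl]-2-(2,4,6-triacetoxyphenyl)-2,3-dihydro-4H-chromen-4-one | C=C(C)[C@@H](CC=C(C)C)Cc1c(O)cc2c(c1O)C(=O)C[C@@H](c1c(OC(C)=O)cc(OC(C)=O)cc1OC(C)=O)O2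
A7 | alternative 2 | 1-methoxy-2-[(S)-lavandulyl]-1,3-bis(trimethylsilyloxy)buta-1,3-diene | C=C(C)[C@@H](CC=C(C)C)CC(C(=C)O[Si](C)(C)C)=C(OC)O[Si](C)(C)C
A8 | alternative 2 | (2S)-5-bromo-2-(2,4,6-triacetoxyphenyl)-2,3-dihydro-4H-pyran-4-one | O=C1C[C@@H](c2c(OC(C)=O)cc(OC(C)=O)cc2OC(C)=O)OC=C1Br
A9 | alternative 3 | (2S,4S)-4-methoxy-5,7-bis(tert-butyldimethylsilyloxy)-6-[(S)-lavandulyl]-2-(2,4,6-triacetoxyphenyl)chroman (2,4-cis) | C=C(C)[C@@H](CC=C(C)C)Cc1c(O[Si](C)(C)C(C)(C)C)cc2c(c1O[Si](C)(C)C(C)(C)C)[C@@H](OC)C[C@@H](c1c(OC(C)=O)cc(OC(C)=O)cc1OC(C)=O)O2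
A10 | alternative 3 | 2-hydroxy-4,6-bis(tert-butyldimethylsilyloxy)-5-[(S)-lavandulyl]benzaldehyde | C=C(C)[C@@H](CC=C(C)C)Cc1c(O[Si](C)(C)C(C)(C)C)cc(O)c(C=O)c1O[Si](C)(C)C(C)(C)C
A11 | alternative 3 | trimethyl orthoformate | COC(OC)OC
A12 | alternative 3 | 2-ethenylbenzene-1,3,5-triyl triacetate | C=Cc1c(OC(C)=O)cc(OC(C)=O)cc1OC(C)=O
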